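## Structural features

Derrisdione A (16) is an unsymmetrical benzil. A two-carbon 1,2-diketone chain joins ring B, a 4-hydroxyphenyl group, to C6 of a 2,2-dimethyl-2H-chromene.

Ring A, the benzene ring of the chromene, carries no hydrogen. Going round from C6 (diketone), it bears OH at C7 (hydrogen-bonded to the nearer ketone), a 3-methylbut-2-enyl group at C8, the pyran oxygen at C8a, the pyran C4 at C4a, and OMe at C5.

There is no stereocentre and no double bond with a configuration to control, so no stereochemical relationship has to be set.

The diketone is fragile in four ways: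
- It takes up hydrogen on palladium.
- It undergoes benzilic acid rearrangement in strong base.
- It condenses with 1,2-diamines.
- It can close reversibly with the C7 hydroxyl.

The two electron-rich alkenes are also fragile. They do not survive ozone, trivalent thallium or hydrogenation, and acid closes the prenyl group onto a neighbouring phenol.

The real difficulty has two parts. The first is regiochemical: three phloroglucinol-type oxygens must end up as OH, OMe and pyran O, and two C5 units must go to two similar ring carbons. The second is timing: all oxidative chemistry that creates the diketone must be finished before either alkene exists.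

The key step exploits the array ring B–C(=O)–C(=O)–C6–C7–OH. This is the ring B–C3–C4–C4a–C8a–O1 array of an isoflavone that lacks only C2. An isoflavone can therefore carry the diketone and the C7 hydroxyl in masked form, and it is itself reached by moving ring B along a chalcone.

## Logic of the disconnections

Ring A of the open benzils is numbered C1 (diketone), C2 (OH), C3, C4 (OH), C5, C6 (OMe).

**16 ⇒ 13 + 14.**
- Bonds cut: the pyran O1–C2 and C4–C4a bonds.
- Reason: the styrene-type alkene is the most sensitive group, so it is made last. With the prenyl group already at C3, only C5 of ring A is open, so the ring can form in one direction only.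
- Gain: one ring and five carbons are removed.
- Demand: the condensation must tolerate a free diketone and three phenols. This excludes primary diamine catalysts and strong acid.

**13 ⇒ 11 + 12.**
- Bond cut: the bond between C3 of ring A and the prenyl CH2.
- Reason: C3 lies between the two hydroxyls and para to the methoxy group, so it is the most nucleophilic carbon of the ring.
- Gain: an alkene-free triphenol, which permits oxidative chemistry at every earlier stage.
- Demand: the forward step needs carbon over oxygen alkylation, C3 over C5, and one alkylation only, all in the presence of the ring B phenol.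

**11 ⇒ 9 (through 10).**
- Change: one carbon is put back between the C2 oxygen of ring A and the ring B-bearing carbonyl carbon. The hydroxy-diketone then becomes a pyranone C2=C3 double bond.
- Reason: this masks the diketone and singles out one of three phenolic oxygens.
- Gain: the 1,2-dioxygenation problem becomes an alkene cleavage.
- Demand: the forward cleavage must touch only C2=C3. The two remaining phenols are therefore carried as electron-poor acetates, which leave together with the formate.

**9 ⇒ 7 (through 8).**
- Change: only O-substituents change, from acyl to benzyl.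
- Reason: the aryl shift needs donor ethers that resist acid, whereas ozone needs acceptor esters. Hydrogenolysis is placed here because no diketone is yet present to be reduced.
- Gain: safety, not skeletal simplification.
- Demand: hydrogen uptake must stop before C2=C3 is saturated.

**7 ⇒ 5 (through 6).**
- Bonds cut: the ring B–C3 bond, with ring B returned to the neighbouring carbon, and the O1–C2 bond.
- Gain: the pyranone opens and the 1,2-diaryl skeleton becomes a 1,3-diarylpropenone, which an aldol condensation can deliver.
- Demand: ring B must be a strong migrating group, the substrate must hold no other alkene, and the ortho phenol must stay a spectator until the acid stage.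

**5 ⇒ 3 + 4.**
- Bond cut: the Cα=Cβ double bond.
- Gain: two aromatic building blocks of similar size, so this is the convergent point.
- Demand: only one partner may be enolisable.

**3 ⇒ 1 + 2.**
- Bond cut: the O–CH2Ph bond at the 4'-oxygen.
- Demand: the two hydroxyls of 1 must be distinguished. The hydrogen bond of the 2'-hydroxyl to the ketone does this.

## Other disconnections considered

**Alternative 1:**
- Cut: both aryl–carbonyl bonds. The two diketone carbons are treated as a C2 dielectrophile, 1,4-dimethylpiperazine-2,3-dione A2.
- Forward step: the aryllithium from the fully substituted ring A bromide 6-bromo-5-methoxy-7-(methoxymethoxy)-2,2-dimethyl-8-(3-methylbut-2-enyl)-2H-chromene A3 would add to one amide carbonyl. The aryllithium from 1-bromo-4-(methoxymethoxy)benzene A4 would add to the other. Acid would then collapse both hemiaminal alkoxides to the bis(methoxymethyl) ether of derrisdione A, A1.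
- In favour:
  - The diketone appears at the correct oxidation level without any oxidant, so both alkenes may already be present.
  - The union is convergent and late.
  - Neither thallium nor ozone is needed.
  - The ring B phenol stays masked while ring A is decorated.
  - On all four points this plan is better than the chosen one.
- Against:
  - The whole regiochemical problem is moved into A3. That compound has to be built without the chelating ketone that distinguishes the two hydroxyls in the chosen route.
  - The ring A aryllithium is flanked by two alkoxy groups and should add slowly. Incomplete first addition would let the second nucleophile add twice.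
  - The last step removes two acetals with acid next to an ortho-prenyl phenol and a chromene, which invites ring closure of the prenyl group.
- Step economy: the longest linear sequence should be about equal once A3 is counted, so this plan is level on length and better on convergence.

**Alternative 2:**
- Cut: two ring A carbon–carbon bonds, so that ring A is made from acyclic and four-membered pieces.
- Forward step: 3-methoxycyclobut-2-en-1-one A6 would be heated with the siloxyalkyne triisopropyl[(5-methylhex-4-en-1-yn-1-yl)oxy]silane A7. The sequence would be electrocyclic opening, [2+2] addition, a second opening and 6π closure. The product would be 5-methoxy-2-(3-methylbut-2-enyl)-3-(triisopropylsilyloxy)phenol A5.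
- In favour:
  - The polarity of the ynol ether places the prenyl group between two oxygens without ambiguity.
  - The two oxygens emerge differentiated as OH and silyl ether.
  - On regiocontrol of the prenyl group this plan is clearly better than step 6 of the chosen route.
- Against:
  - Neither A6 nor A7 is a catalogue compound, and each needs its own multistep preparation.
  - A5 still lacks the pyran ring and the whole aroyl-carbonyl unit.
  - The last free position would have to be acylated on a crowded, acid-sensitive, alkene-bearing arene. The diketone, the defining feature of 16, is not addressed at all.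
- Comparison: the cascade is mechanistically elegant but purely thermal, with no handle for correction. In step count it should be markedly longer than the chosen plan.

**Alternative 3:**
- Cut: the pyran C3=C4 double bond.
- Forward step: the second-generation Grubbs catalyst RuCl2(=CHPh)(PCy3)(H2IMes) would join the vinyl group and the tertiary allyl ether of 2-ethenyl-1-methoxy-5-(methoxymethoxy)-4-(3-methylbut-2-enyl)-3-[(2-methylbut-3-en-2-yl)oxy]benzene A9. The product would be 5-methoxy-7-(methoxymethoxy)-2,2-dimethyl-8-(3-methylbut-2-enyl)-2H-chromene A8.
- In favour: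
  - The conditions are neutral and catalytic.
  - The position of the ring is fixed by where the two olefins sit. On this point the plan is the equal of the chosen route, in which only one ring carbon is free.
- Against:
  - The tertiary allyl aryl ether of A9 is hard to make and is prone to sigmatropic rearrangement on warming.
  - The ortho vinyl group costs extra steps.
  - The prenyl alkene, ortho to the same ether, offers the ruthenium carbene a competing seven-membered closure.
- Comparison: the plan spends its key step on the ring that one condensation with 14 closes in the chosen route. The diketone and the prenyl regiochemistry remain unsolved, so it is weaker on strategy and longer in steps.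

Key step: step 3

Assumption: the 2-hydroxybenzils 11, 13 and 16 are treated as the open, hydrogen-bonded diketones. Reversible closure of the ortho hydroxyl onto the far ketone is taken not to change the course of any step.

## Steps

Step 1
Reactants: 1 1-(2,4-dihydroxy-6-methoxyphenyl)ethan-1-one; 2 benzyl bromide
Product: 3 1-[4-(benzyloxy)-2-hydroxy-6-methoxyphenyl]ethan-1-one
Conditions: BnBr (1.05 equiv), K2CO3, acetone, reflux
Reagents that add atoms: benzyl bromide (2), BrCc1ccccc1
Why: Williamson ether synthesis; the 2'-hydroxyl is locked in a hydrogen bond to the ketone and is much less acidic and nucleophilic than the 4'-hydroxyl, so a weak base and one equivalent of 2 should alkylate O-4' only.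

Step 2
Reactants: 3 1-[4-(benzyloxy)-2-hydroxy-6-methoxyphenyl]ethan-1-one; 4 4-(benzyloxy)benzaldehyde
Product: 5 (E)-1-[4-(benzyloxy)-2-hydroxy-6-methoxyphenyl]-3-[4-(benzyloxy)phenyl]prop-2-en-1-one
Conditions: KOH (50% aq), EtOH, rt; then cold dilute HCl
Reagents that add atoms: 4-(benzyloxy)benzaldehyde (4), O=Cc1ccc(OCc2ccccc2)cc1
Why: Claisen–Schmidt condensation; 4 cannot enolise, and E1cB loss of water gives the conjugated E-alkene as the thermodynamic isomer. In strong base the product rests as its phenolate, which holds back oxa-Michael closure, and cold acidification should precipitate 5.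

Step 3
Reactants: 5 (E)-1-[4-(benzyloxy)-2-hydroxy-6-methoxyphenyl]-3-[4-(benzyloxy)phenyl]prop-2-en-1-one
Product: 7 7-(benzyloxy)-3-[4-(benzyloxy)phenyl]-5-methoxy-4H-chromen-4-one, via dimethyl acetal 6 (not isolated)
Conditions: Tl(NO3)3·3H2O (1.1 equiv), MeOH–CH2Cl2, rt; filter off TlNO3; then 10% aq HCl, MeOH, reflux
Reagents that add atoms: methanol, CO (its two methoxy groups stand only in 6 and leave again on ring closure)
Why: Trivalent thallium adds as an electrophile to Cα of the enone while methanol is captured at the benzylic β-carbon (oxythallation). Heterolysis of the weak C–Tl bond, with reduction to monovalent thallium, is assisted by ring B, which bridges as a phenonium ion and ends on Cα; the oxocarbenium ion left at the former β-carbon takes up a second methanol and gives racemic 6. The closest known reaction type is the oxidative 1,2-aryl rearrangement of 2'-hydroxychalcones to isoflavones with Tl(NO3)3 in methanol. Acid then ionises the acetal, the ortho phenol oxygen attacks the oxocarbenium carbon in a 6-exo-trig closure, and loss of the second methanol sets up the C2=C3 double bond of the pyranone. No stereocentre remains, because the one at Cα of 6 becomes planar in that elimination. The step needs migration to outrun attack of the phenol oxygen on Cα (a five-membered closure) and oxidation of ring A. The para-benzyloxy group makes ring B a powerful neighbouring group, the phenol is deactivated by its hydrogen bond to the ketone, the benzyl ethers resist the nitric and hydrochloric acid, and the enone is the only alkene in the molecule.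

Step 4
Reactants: 7 7-(benzyloxy)-3-[4-(benzyloxy)phenyl]-5-methoxy-4H-chromen-4-one
Product: 9 4-[7-(acetyloxy)-5-methoxy-4-oxo-4H-chromen-3-yl]phenyl acetate, via 5-O-methylgenistein 8 (not isolated)
Conditions: H2 (1 atm), 10% Pd/C, THF, rt, stopped at two equivalents of H2; filter (Celite); then Ac2O, pyridine, DMAP (cat.), rt
Reagents that add atoms: acetic anhydride, CC(=O)OC(C)=O
Why: Hydrogenolysis of aryl benzyl ethers is much faster than saturation of the push–pull C2=C3 bond, and it is placed here because a 1,2-diketone would itself take up hydrogen on palladium. Acetylation under nucleophilic catalysis makes the sparingly soluble 8 soluble in CH2Cl2 and turns both phenols into electron-poor aryl esters that ozone should leave alone.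

Step 5
Reactants: 9 4-[7-(acetyloxy)-5-methoxy-4-oxo-4H-chromen-3-yl]phenyl acetate
Product: 11 1-(2,4-dihydroxy-6-methoxyphenyl)-2-(4-hydroxyphenyl)ethane-1,2-dione, via aryl formate 10 (not isolated)
Conditions: O3 (metered), CH2Cl2, −78 °C; Me2S, −78 °C to rt; evaporate; then K2CO3, MeOH, 0 °C; 1 M HCl
Reagents that add atoms: ozone, [O-][O+]=O
Why: Ozonolysis (Criegee mechanism) of the only non-aromatic C=C bond turns C3 into the second ketone and C2 into a formyl group on the former O1, and Me2S reduces the peroxidic intermediate. Base-promoted transesterification then removes the formate and both acetates in one operation; the phenolates formed push electron density into both ketones and should shield the diketone from methoxide at 0 °C.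

Step 6
Reactants: 11 1-(2,4-dihydroxy-6-methoxyphenyl)-2-(4-hydroxyphenyl)ethane-1,2-dione; 12 1-bromo-3-methylbut-2-ene
Product: 13 1-[2,4-dihydroxy-6-methoxy-3-(3-methylbut-2-en-1-yl)phenyl]-2-(4-hydroxyphenyl)ethane-1,2-dione
Conditions: KOH (3.2 equiv), MeOH–H2O, 0 °C; prenyl bromide (1.0 equiv, slow addition), 0 °C to rt; 1 M HCl
Reagents that add atoms: 1-bromo-3-methylbut-2-ene (12), CC(C)=CCBr
Why: Nuclear prenylation, that is C-alkylation of the ambident phenolate of a 2,4-dihydroxyaryl ketone; C3 is ortho to both phenolate oxygens and para to OMe, so it is the most electron-rich carbon, and the protic medium shields the oxygen centres by hydrogen bonding. Slow addition of one equivalent of 12 limits a second alkylation, and the ring B phenolate is delocalised into the diketone and can react only at oxygen.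

Step 7
Reactants: 13 1-[2,4-dihydroxy-6-methoxy-3-(3-methylbut-2-en-1-yl)phenyl]-2-(4-hydroxyphenyl)ethane-1,2-dione; 14 3-methylbut-2-enal
Product: 16 1-[7-hydroxy-5-methoxy-2,2-dimethyl-8-(3-methylbut-2-en-1-yl)-2H-chromen-6-yl]-2-(4-hydroxyphenyl)ethane-1,2-dione (derrisdione A), via ortho-quinone methide 15 (not isolated)
Conditions: prenal (3 equiv), pyridine, 115 °C (sealed tube)
Reagents that add atoms: 3-methylbut-2-enal (14), CC(C)=CC=O
Why: Pyridine-catalysed chromenylation of a mono-chelated meta-dihydric phenol; C5, the only free carbon of ring A, attacks the aldehyde, loss of water gives 15, and oxa-6π electrocyclisation closes the pyran through the non-chelated O-4. A tertiary amine is chosen because the 1,2-diamine salts often used for this condensation would condense with the 1,2-diketone, and ring B is too electron-poor to react.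

## Compound list

1 | 1-(2,4-dihydroxy-6-methoxyphenyl)ethan-1-one (2',4'-dihydroxy-6'-methoxyacetophenone) | COc1cc(O)cc(O)c1C(C)=O | starting material
2 | benzyl bromide | BrCc1ccccc1 | starting material
3 | 1-[4-(benzyloxy)-2-hydroxy-6-methoxyphenyl]ethan-1-one | COc1cc(OCc2ccccc2)cc(O)c1C(C)=O | intermediate
4 | 4-(benzyloxy)benzaldehyde | O=Cc1ccc(OCc2ccccc2)cc1 | starting material
5 | (E)-1-[4-(benzyloxy)-2-hydroxy-6-methoxyphenyl]-3-[4-(benzyloxy)phenyl]prop-2-en-1-one | COc1cc(OCc2ccccc2)cc(O)c1C(=O)/C=C/c1ccc(OCc2ccccc2)cc1 | intermediate
6 | 1-[4-(benzyloxy)-2-hydroxy-6-methoxyphenyl]-2-[4-(benzyloxy)phenyl]-3,3-dimethoxypropan-1-one (racemic, not isolated) | COc1cc(OCc2ccccc2)cc(O)c1C(=O)C(C(OC)OC)c1ccc(OCc2ccccc2)cc1 | intermediate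
7 | 7-(benzyloxy)-3-[4-(benzyloxy)phenyl]-5-methoxy-4H-chromen-4-one | COc1cc(OCc2ccccc2)cc2occ(-c3ccc(OCc4ccccc4)cc3)c(=O)c12 | intermediate
8 | 7-hydroxy-3-(4-hydroxyphenyl)-5-methoxy-4H-chromen-4-one (5-O-methylgenistein, not isolated) | COc1cc(O)cc2occ(-c3ccc(O)cc3)c(=O)c12 | intermediate
9 | 4-[7-(acetyloxy)-5-methoxy-4-oxo-4H-chromen-3-yl]phenyl acetate | COc1cc(OC(C)=O)cc2occ(-c3ccc(OC(C)=O)cc3)c(=O)c12 | intermediate
10 | 5-(acetyloxy)-2-{[4-(acetyloxy)phenyl](oxo)acetyl}-3-methoxyphenyl formate (not isolated) | COc1cc(OC(C)=O)cc(OC=O)c1C(=O)C(=O)c1ccc(OC(C)=O)cc1 | intermediate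
11 | 1-(2,4-dihydroxy-6-methoxyphenyl)-2-(4-hydroxyphenyl)ethane-1,2-dione | COc1cc(O)cc(O)c1C(=O)C(=O)c1ccc(O)cc1 | intermediate
12 | 1-bromo-3-methylbut-2-ene (prenyl bromide) | CC(C)=CCBr | starting material
13 | 1-[2,4-dihydroxy-6-methoxy-3-(3-methylbut-2-en-1-yl)phenyl]-2-(4-hydroxyphenyl)ethane-1,2-dione | COc1cc(O)c(CC=C(C)C)c(O)c1C(=O)C(=O)c1ccc(O)cc1 | intermediate
14 | 3-methylbut-2-enal (prenal) | CC(C)=CC=O | starting material
15 | (6Z)-3-hydroxy-4-[(4-hydroxyphenyl)(oxo)acetyl]-5-methoxy-2-(3-methylbut-2-en-1-yl)-6-(3-methylbut-2-en-1-ylidene)cyclohexa-2,4-dien-1-one (not isolated) | O=C1C(CC=C(C)C)=C(O)C(C(=O)C(=O)c2ccc(O)cc2)=C(OC)/C1=C/C=C(C)C | intermediate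
16 | 1-[7-hydroxy-5-methoxy-2,2-dimethyl-8-(3-methylbut-2-en-1-yl)-2H-chromen-6-yl]-2-(4-hydroxyphenyl)ethane-1,2-dione (derrisdione A) | COc1c2c(c(CC=C(C)C)c(O)c1C(=O)C(=O)c1ccc(O)cc1)OC(C)(C)C=C2 | target

## Step count and least certain steps

Total step count: 7. Steps 3, 4, 5 and 7 each pass through one compound that is not isolated.

Longest linear sequence: 7 steps from 1. Compounds 2, 4, 12 and 14 are bought.

**Step 3 (key step).**

What may go wrong:
- The neighbouring phenol oxygen, not ring B, may capture the thallated enone. This is a five-membered closure that competes whenever migration is slow.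
- Trivalent thallium and the liberated nitric acid may oxidise or nitrate the electron-rich ring A.
- The low solubility of 5 in methanol lengthens the exposure.
- The toxicity of thallium salts burdens handling and purification.

Fallback: the ring B–C3 bond is made by cross-coupling instead of migration. The fallback sets out from 3 and rejoins the route at 7.
- Me2NCH(OMe)2 in toluene at 90 °C should give the enaminone (E)-1-[4-(benzyloxy)-2-hydroxy-6-methoxyphenyl]-3-(dimethylamino)prop-2-en-1-one F1.
- Iodine in CHCl3 should close and iodinate it to 7-(benzyloxy)-3-iodo-5-methoxy-4H-chromen-4-one F2.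
- Suzuki–Miyaura coupling with commercial 4-(benzyloxy)phenylboronic acid (Pd(PPh3)4, K2CO3, dioxane–H2O, 80 °C) should give 7.

**Step 5.**

What may go wrong:
- Acyl migration within the peroxidic intermediate that sits next to the C4 ketone (anomalous ozonolysis) would also cut the C3–C4 bond.
- Over-dosing of ozone would lead to attack on ring A.
- Base-induced rearrangement of the diketone could occur during deacylation.

Fallback: C2 is removed hydrolytically and the oxidation level is raised afterwards. The fallback sets out from 7, bypasses steps 4 and 5, and rejoins at 11.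
- KOH in aqueous EtOH at reflux should add hydroxide at C2 and expel formate. The product is the deoxybenzoin 1-[4-(benzyloxy)-2-hydroxy-6-methoxyphenyl]-2-[4-(benzyloxy)phenyl]ethan-1-one F3.
- Riley oxidation (SeO2, dioxane–H2O, reflux) should give 1-[4-(benzyloxy)-2-hydroxy-6-methoxyphenyl]-2-[4-(benzyloxy)phenyl]ethane-1,2-dione F4.
- Acidolysis of both benzyl ethers (CF3CO2H, pentamethylbenzene as cation trap, rt) avoids hydrogen on the diketone and should give 11.

**Step 6.**

What may go wrong:
- O-alkylation may occur at the ring B phenolate or at O-4.
- Alkylation may go to C5 instead of C3.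
- A second alkylation may follow the first.
- The diketone may suffer slow base damage.

These risks arise because three phenolates of similar acidity compete for one electrophile.

Fallback: the carbon is delivered through oxygen by a sigmatropic shift from the one hydroxyl that the isoflavone had masked. The fallback sets out from 9 and rejoins at 13.
- Ozonolysis as in step 5 gives 10. Brief treatment with aqueous NaHCO3 in THF at 0 °C should remove only the formate, giving 4-{[4-(acetyloxy)-2-hydroxy-6-methoxyphenyl](oxo)acetyl}phenyl acetate F5.
- Mitsunobu reaction with allyl alcohol (PPh3, DIAD, THF) is neutral, so the acetates stay. It should give the allyl ether 4-{[4-(acetyloxy)-2-methoxy-6-(prop-2-en-1-yloxy)phenyl](oxo)acetyl}phenyl acetate F6.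
- Aromatic Claisen rearrangement (1,2-dichlorobenzene, 180 °C) can reach only C3. It should give 4-{[4-(acetyloxy)-2-hydroxy-6-methoxy-3-(prop-2-en-1-yl)phenyl](oxo)acetyl}phenyl acetate F7.
- Cross metathesis with 2-methylbut-2-ene (RuCl2(=CHPh)(PCy3)(H2IMes), CH2Cl2, 40 °C) should give 4-{[4-(acetyloxy)-2-hydroxy-6-methoxy-3-(3-methylbut-2-en-1-yl)phenyl](oxo)acetyl}phenyl acetate F8.
- K2CO3 in MeOH at 0 °C should give 13.

**Step 7.**

What may go wrong:
- Attack of the crowded C5, flanked by OH and OMe and deactivated by the acyl group, on the aldehyde may be slow.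
- Self-condensation of 14 may occur at the temperature needed.
- 13 may be lost slowly on long heating.

Fallback: the carbon–carbon bond is formed inside a boron template that ties the aldehyde to O-4. The fallback sets out from 13 and rejoins at 16.
- PhB(OH)2, 14 and acetic acid in toluene under water separation should give the benzodioxaborinine 1-[7-hydroxy-5-methoxy-8-(3-methylbut-2-en-1-yl)-4-(2-methylprop-1-en-1-yl)-2-phenyl-4H-1,3,2-benzodioxaborinin-6-yl]-2-(4-hydroxyphenyl)ethane-1,2-dione F9 (racemic).
- Continued heating should fragment F9 to 15, which closes to 16.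

## Further compounds

F1 | step 3 | (E)-1-[4-(benzyloxy)-2-hydroxy-6-methoxyphenyl]-3-(dimethylamino)prop-2-en-1-one | COc1cc(OCc2ccccc2)cc(O)c1C(=O)/C=C/N(C)C
F2 | step 3 | 7-(benzyloxy)-3-iodo-5-methoxy-4H-chromen-4-one | COc1cc(OCc2ccccc2)cc2occ(I)c(=O)c12
F3 | step 5 | 1-[4-(benzyloxy)-2-hydroxy-6-methoxyphenyl]-2-[4-(benzyloxy)phenyl]ethan-1-one | COc1cc(OCc2ccccc2)cc(O)c1C(=O)Cc1ccc(OCc2ccccc2)cc1
F4 | step 5 | 1-[4-(benzyloxy)-2-hydroxy-6-methoxyphenyl]-2-[4-(benzyloxy)phenyl]ethane-1,2-dione | COc1cc(OCc2ccccc2)cc(O)c1C(=O)C(=O)c1ccc(OCc2ccccc2)cc1
F5 | step 6 | 4-{[4-(acetyloxy)-2-hydroxy-6-methoxyphenyl](oxo)acetyl}phenyl acetate | COc1cc(OC(C)=O)cc(O)c1C(=O)C(=O)c1ccc(OC(C)=O)cc1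
F6 | step 6 | 4-{[4-(acetyloxy)-2-methoxy-6-(prop-2-en-1-yloxy)phenyl](oxo)acetyl}phenyl acetate | COc1cc(OC(C)=O)cc(OCC=C)c1C(=O)C(=O)c1ccc(OC(C)=O)cc1
F7 | step 6 | 4-{[4-(acetyloxy)-2-hydroxy-6-methoxy-3-(prop-2-en-1-yl)phenyl](oxo)acetyl}phenyl acetate | COc1cc(OC(C)=O)c(CC=C)c(O)c1C(=O)C(=O)c1ccc(OC(C)=O)cc1
F8 | step 6 | 4-{[4-(acetyloxy)-2-hydroxy-6-methoxy-3-(3-methylbut-2-en-1-yl)phenyl](oxo)acetyl}phenyl acetate | COc1cc(OC(C)=O)c(CC=C(C)C)c(O)c1C(=O)C(=O)c1ccc(OC(C)=O)cc1
F9 | step 7 | 1-[7-hydroxy-5-methoxy-8-(3-methylbut-2-en-1-yl)-4-(2-methylprop-1-en-1-yl)-2-phenyl-4H-1,3,2-benzodioxaborinin-6-yl]-2-(4-hydroxyphenyl)ethane-1,2-dione (racemic) | COc1c(C(=O)C(=O)c2ccc(O)cc2)c(O)c(CC=C(C)C)c2OB(c3ccccc3)OC(C=C(C)C)c12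
A1 | alternative 1 | bis(methoxymethyl) ether of derrisdione A | COc1c(C(=O)C(=O)c2ccc(OCOC)cc2)c(OCOC)c(CC=C(C)C)c2c1C=CC(C)(C)O2
A2 | alternative 1 | 1,4-dimethylpiperazine-2,3-dione | CN1CCN(C)C(=O)C1=O
A3 | alternative 1 | 6-bromo-5-methoxy-7-(methoxymethoxy)-2,2-dimethyl-8-(3-methylbut-2-enyl)-2H-chromene | COc1c(Br)c(OCOC)c(CC=C(C)C)c2c1C=CC(C)(C)O2
A4 | alternative 1 | 1-bromo-4-(methoxymethoxy)benzene | COCOc1ccc(Br)cc1
A5 | alternative 2 | 5-methoxy-2-(3-methylbut-2-enyl)-3-(triisopropylsilyloxy)phenol | COc1cc(O)c(CC=C(C)C)c(O[Si](C(C)C)(C(C)C)C(C)C)c1
A6 | alternative 2 | 3-methoxycyclobut-2-en-1-one | COC1=CC(=O)C1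
A7 | alternative 2 | triisopropyl[(5-methylhex-4-en-1-yn-1-yl)oxy]silane | CC(C)=CCC#CO[Si](C(C)C)(C(C)C)C(C)C
A8 | alternative 3 | 5-methoxy-7-(methoxymethoxy)-2,2-dimethyl-8-(3-methylbut-2-enyl)-2H-chromene | COc1cc(OCOC)c(CC=C(C)C)c2c1C=CC(C)(C)O2
A9 | alternative 3 | 2-ethenyl-1-methoxy-5-(methoxymethoxy)-4-(3-methylbut-2-enyl)-3-[(2-methylbut-3-en-2-yl)oxy]benzene | COc1cc(OCOC)c(CC=C(C)C)c(OC(C)(C)C=C)c1C=C
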